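## Retrosynthetic overview

1. Remove the acetate. Open the α-methylene-γ-lactone (second ring formed) to a cembratetraene-2,6,16-triol. In the forward sense, C16 is oxidised and closes onto the C2 oxygen.
2. Remove the C16 hydroxyl. In the forward sense, the isopropenyl methyl of a cembra-3,7,11,15(17)-tetraene-2,6-diol is hydroxylated.
3. Cut the 14-membered carbocycle (first ring formed) at C1–C2. In the forward sense, the terminal isopropylidene of acyclic (5R)-5-hydroxygeranylgeranial attacks its own Lewis-acid-activated enal carbon and a proton is lost to give the isopropenyl group (macrocyclic carbonyl-ene). This sets C1 and C2.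
4. Cut the C20 chain at C5–C6. In the forward sense, (E,E)-farnesal (C15) and the silyl dienol ether of prenal (C5) combine in an enantioselective vinylogous Mukaiyama aldol. This sets C6.

Assumption: cembrane numbering is used (C1 carries C15–C17, C2 the lactone oxygen, C6 the acetate), and the L-tryptophan-derived boron catalyst is taken to direct attack to the Re face of the aldehyde; if the sense is opposite, the equally cheap D-tryptophan catalyst is used.

## Route

Step 1
Reactants: 1 (2E,6E)-farnesol
Product: 2 (2E,6E)-farnesal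
Conditions: [Cu(MeCN)4]OTf (5 mol %), bpy (5 mol %), TEMPO (5 mol %), NMI (10 mol %), air, MeCN, rt
Reagents that add atoms: none
Why: Cu/nitroxyl aerobic alcohol oxidation takes a primary allylic alcohol to the enal at room temperature without E/Z leakage and without touching the isolated trisubstituted alkenes; no stereocentre is formed.

Step 2
Reactants: 3 3-methylbut-2-enal (prenal)
Product: 4 (E)-1-(tert-butyldimethylsilyloxy)-3-methylbuta-1,3-diene
Conditions: TBSOTf (1.05 equiv), Et3N (1.3 equiv), Et2O, 0 °C to rt; distil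
Reagents that add atoms: TBSOTf, CC(C)(C)[Si](C)(C)OS(=O)(=O)C(F)(F)F
Why: Soft enolisation (O-silylation of the s-trans enal, then γ-deprotonation by the amine) gives the 1-silyloxydiene as the E enol ether; no stereocentre is formed.

Step 3
Reactants: 2 (2E,6E)-farnesal (2.5 equiv, surplus recovered); 4 (E)-1-(tert-butyldimethylsilyloxy)-3-methylbuta-1,3-diene
Product: 5 (2E,5R,6E,10E)-5-hydroxy-3,7,11,15-tetramethylhexadeca-2,6,10,14-tetraenal
Conditions: B-phenyl oxazaborolidinone from N-Ts-L-tryptophan and PhBCl2 (0.5 equiv), i-PrOH (1.1 equiv), EtCN, −78 °C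
Reagents that add atoms: none
Why: In this catalytic enantioselective vinylogous Mukaiyama aldol reaction of an aldehyde-derived dienolate, the boron Lewis acid binds the formyl group of 2 and its indole shields the Si face, so the γ-carbon of s-trans 4 attacks the Re face through an open transition state, which sets cembrane C6 as R and the new C3=C4 bond as E, while the excess of 2 keeps the equally reactive product enal from adding a second diene.

Step 4
Reactants: 5 (2E,5R,6E,10E)-5-hydroxy-3,7,11,15-tetramethylhexadeca-2,6,10,14-tetraenal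
Product: 7 (1R,2S,3E,6R,7E,11E)-cembra-3,7,11,15(17)-tetraene-2,6-diol, via chloro(methyl)aluminium alkoxide 6 (not isolated)
Conditions: Me2AlCl (1.0 equiv), CH2Cl2, −78 °C; then syringe pump (12 h) into Me2AlCl (2.5 equiv), CH2Cl2, final 1 mM, −78 to −30 °C; aq Rochelle salt; chromatography
Reagents that add atoms: none
Why: Proposed new method: the C6 hydroxyl is first masked in situ as aluminium alkoxide 6 (methane loss), Me2AlCl then turns the E-enal into a 1-oxyallyl cation equivalent that is attacked at C2 by the distal, least hindered and most nucleophilic isopropylidene group (the E geometry forbids six-ring closure onto C7=C8, which is also deactivated by the allylic oxygen, and ten-ring closure onto C11=C12 is strained), a methyl hydrogen passes to oxygen through a chair-like six-centre transition state with C3 anti to C15 to give the trans isopropenyl carbinol, and the outward-pointing C6 O-aluminium group (C6–H eclipsed with C7=C8 by A1,3 strain) is relied on to bias attack to the Re face of C2 (1R,2S), any (1S,2R,6R) diastereomer being removed by chromatography; the closest known reaction types are the type I carbonyl-ene cyclisations of citronellal to isopulegol and of neral to trans-isopiperitenol, the alkylaluminium-chloride-promoted 14-membered ene closure of isopropylidene-terminated ynals, and the SnCl4 cyclisation of geranylgeranoyl chloride to a cembrane ketone.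

Step 5
Reactants: 7 (1R,2S,3E,6R,7E,11E)-cembra-3,7,11,15(17)-tetraene-2,6-diol
Product: 10 (1R,2S,3E,6R,7E,11E)-cembra-3,7,11,15(17)-tetraene-2,6,16-triol, via trilithio species 8 (not isolated), via allyl dimethyl boronate 9 (not isolated)
Conditions: n-BuLi (3.3 equiv), TMEDA (3.3 equiv), Et2O–hexane, 0 °C to rt; B(OMe)3, −78 °C to rt; H2O2, aq NaOH, 0 °C
Reagents that add atoms: hydrogen peroxide, OO
Why: In this alkoxide-assisted allylic metalation followed by borylation and oxidation, as with isopulegol, isoprenol and limonene, the methyl of the 1,1-disubstituted alkene is the kinetically most acidic allylic site and sits next to the C2 lithium alkoxide, the 2-substituted allyl anion has two equivalent CH2 termini so no regioisomer can form, lithium rather than potassium alkoxides keep the anionic oxy-Cope pathway slow, and no stereocentre is touched.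

Step 6
Reactants: 10 (1R,2S,3E,6R,7E,11E)-cembra-3,7,11,15(17)-tetraene-2,6,16-triol
Product: 13 (1R,2S,3E,6R,7E,11E)-6-hydroxycembra-3,7,11,15(17)-tetraen-16,2-olide, via hydroxy enal 11 (not isolated), via lactol 12 (not isolated)
Conditions: TEMPO (0.2 equiv), PhI(OAc)2 (2.3 equiv), CH2Cl2, 0 °C to rt
Reagents that add atoms: none
Why: In this nitroxyl-catalysed chemoselective oxidative lactonisation of a 1,4-diol, the oxoammonium salt oxidises the unhindered primary allylic alcohol much faster than the two secondary ones, enal 11 closes onto the C2 hydroxyl to lactol 12, and the lactol is oxidised on to the lactone, so the trans C1/C2 relationship set in step 4 is carried over unchanged.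

Step 7
Reactants: 13 (1R,2S,3E,6R,7E,11E)-6-hydroxycembra-3,7,11,15(17)-tetraen-16,2-olide
Product: 14 (1R,2S,3E,6R,7E,11E)-6-acetoxycembra-3,7,11,15(17)-tetraen-16,2-olide (CNP0206931.1)
Conditions: Ac2O (1.5 equiv), pyridine (3 equiv), DMAP (5 mol %), CH2Cl2, 0 °C
Reagents that add atoms: acetic anhydride, CC(=O)OC(C)=O
Why: DMAP-catalysed O-acylation of the only free hydroxyl proceeds with retention at C6 and leaves the α-methylene lactone intact under these short, mild conditions.

## Compound list

1 | (2E,6E)-farnesol | OC/C=C(\C)CC/C=C(\C)CCC=C(C)C | starting material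
2 | (2E,6E)-farnesal | O=C/C=C(\C)CC/C=C(\C)CCC=C(C)C | intermediate
3 | 3-methylbut-2-enal (prenal) | CC(C)=CC=O | starting material
4 | (E)-1-(tert-butyldimethylsilyloxy)-3-methylbuta-1,3-diene | C=C(C)/C=C/O[Si](C)(C)C(C)(C)C | intermediate
5 | (2E,5R,6E,10E)-5-hydroxy-3,7,11,15-tetramethylhexadeca-2,6,10,14-tetraenal (chain C5 = cembrane C6) | O=C/C=C(\C)C[C@@H](O)/C=C(\C)CC/C=C(\C)CCC=C(C)C | intermediate
6 | O-chloro(methyl)aluminium alkoxide of 5 | O=C/C=C(\C)C[C@@H](O[Al](C)Cl)/C=C(\C)CC/C=C(\C)CCC=C(C)C | intermediate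
7 | (1R,2S,3E,6R,7E,11E)-cembra-3,7,11,15(17)-tetraene-2,6-diol, i.e. (1S,2E,5R,6E,10E,14R)-3,7,11-trimethyl-14-(prop-1-en-2-yl)cyclotetradeca-2,6,10-triene-1,5-diol | O[C@H]1/C=C(\C)C[C@@H](O)/C=C(\C)CC/C=C(\C)CC[C@@H]1C(C)=C | intermediate
8 | 2,6-di-O-lithio-16-lithio derivative of 7 | [Li]O[C@H]1/C=C(\C)C[C@@H](O[Li])/C=C(\C)CC/C=C(\C)CC[C@@H]1C(=C)C[Li] | intermediate
9 | dilithium 2,6-dialkoxide carrying a 16-dimethoxyboryl group | [Li]O[C@H]1/C=C(\C)C[C@@H](O[Li])/C=C(\C)CC/C=C(\C)CC[C@@H]1C(=C)CB(OC)OC | intermediate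
10 | (1R,2S,3E,6R,7E,11E)-cembra-3,7,11,15(17)-tetraene-2,6,16-triol | O[C@H]1/C=C(\C)C[C@@H](O)/C=C(\C)CC/C=C(\C)CC[C@@H]1C(=C)CO | intermediate
11 | (1R,2S,3E,6R,7E,11E)-2,6-dihydroxycembra-3,7,11,15(17)-tetraen-16-al | O[C@H]1/C=C(\C)C[C@@H](O)/C=C(\C)CC/C=C(\C)CC[C@@H]1C(=C)C=O | intermediate
12 | (1R,2S,6R)-2,16-epoxycembra-3,7,11,15(17)-tetraene-6,16-diol (lactol, C16 epimers) | C=C1C(O)O[C@H]2/C=C(\C)C[C@@H](O)/C=C(\C)CC/C=C(\C)CC[C@H]12 | intermediate
13 | (1R,2S,3E,6R,7E,11E)-6-hydroxycembra-3,7,11,15(17)-tetraen-16,2-olide (trans-fused lactone) | C=C1C(=O)O[C@H]2/C=C(\C)C[C@@H](O)/C=C(\C)CC/C=C(\C)CC[C@H]12 | intermediate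
14 | (1R,2S,3E,6R,7E,11E)-6-acetoxycembra-3,7,11,15(17)-tetraen-16,2-olide | C=C1C(=O)O[C@H]2/C=C(\C)C[C@@H](OC(C)=O)/C=C(\C)CC/C=C(\C)CC[C@H]12 | target

## Step count

- Total step count: 7.
- Longest linear sequence: 6 steps (1 → 2 → 5 → 7 → 10 → 13 → 14).

## Three steps most likely to fail

**Step 4.**
- Risks: a β,β-disubstituted enal is a weak enophile, so oligomerisation, methyl transfer from aluminium, or E-to-Z leakage of the enal may outrun the 14-ring closure.
- The control of the C1/C2 sense by remote C6 may also be weak or go the wrong way.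
- The fallback closes the same bond by umpolung instead of cation–olefin chemistry. It sets out from 5 and comes back at 7.
- Catalytic SeO2 with t-BuOOH hydroxylates the terminal E-methyl to give (2E,5R,6E,10E,14E)-5,16-dihydroxy-3,7,11,15-tetramethylhexadeca-2,6,10,14-tetraenal F1.
- CBr4/PPh3 at −30 °C converts only the primary allylic alcohol into (2E,5R,6E,10E,14E)-16-bromo-5-hydroxy-3,7,11,15-tetramethylhexadeca-2,6,10,14-tetraenal F2.
- CrCl2 in THF at high dilution, with a chiral oxazoline–sulfonamide ligand for reagent control, adds the allylchromium through its γ-carbon (C1) to the aldehyde. This is an anti-selective Nozaki–Hiyama–Kishi macrocyclisation, and it gives 7.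

**Step 5.**
- Risks: the C2 and C6 allylic alkoxides can also direct lithiation to the cis methyl groups C18 and C19, and the trianion may be poorly soluble.
- The fallback replaces allylic metalation by chemoselective hydroboration followed by dehydrogenation. It sets out from 7 and comes back at 13.
- 9-BBN followed by H2O2/NaOH attacks only the 1,1-disubstituted alkene and gives (1R,2R,6R)-cembra-3,7,11-triene-2,6,17-triol F3 (C15 epimers).
- TEMPO/PhI(OAc)2 gives (1R,2R,6R)-6-hydroxycembra-3,7,11-trien-16,2-olide F4, the α-methyl lactone.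
- LDA (2.2 equiv) and then PhSeCl give (1S,2S,6R)-6-hydroxy-15-(phenylselanyl)cembra-3,7,11-trien-16,2-olide F5.
- H2O2 oxidation with selenoxide syn-elimination goes towards the methyl group in trans-fused lactones and gives 13.

**Step 3.**
- Risks: product 5 is an enal of about the same reactivity as 2, so a second addition competes.
- The ee and the E/Z ratio with a β-methyl dienol ether and a β,β-disubstituted enal are also untested.
- The fallback uses an ester-level nucleophile whose product cannot react again, at the price of two redox steps. It sets out from 2 and comes back at 5.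
- Methyl 3-methylbut-2-enoate with LDA and then TBSCl gives 1-(tert-butyldimethylsilyloxy)-1-methoxy-3-methylbuta-1,3-diene F6.
- SiCl4 with a chiral bisphosphoramide catalyst (CH2Cl2, −78 °C) joins F6 to 2 and gives methyl (2E,5R,6E,10E)-5-hydroxy-3,7,11,15-tetramethylhexadeca-2,6,10,14-tetraenoate F7.
- DIBAL-H gives (2E,5R,6E,10E)-3,7,11,15-tetramethylhexadeca-2,6,10,14-tetraene-1,5-diol F8.
- The Cu/TEMPO/air system of step 1 oxidises only the primary allylic alcohol and gives 5.

## Further compounds

F1 | step 4 | (2E,5R,6E,10E,14E)-5,16-dihydroxy-3,7,11,15-tetramethylhexadeca-2,6,10,14-tetraenal | O=C/C=C(\C)C[C@@H](O)/C=C(\C)CC/C=C(\C)CC/C=C(\C)CO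
F2 | step 4 | (2E,5R,6E,10E,14E)-16-bromo-5-hydroxy-3,7,11,15-tetramethylhexadeca-2,6,10,14-tetraenal | O=C/C=C(\C)C[C@@H](O)/C=C(\C)CC/C=C(\C)CC/C=C(\C)CBr
F3 | step 5 | (1R,2R,6R)-cembra-3,7,11-triene-2,6,17-triol (C15 epimers) | O[C@H]1/C=C(\C)C[C@@H](O)/C=C(\C)CC/C=C(\C)CC[C@@H]1C(C)CO
F4 | step 5 | (1R,2R,6R)-6-hydroxycembra-3,7,11-trien-16,2-olide (C15 epimers) | CC1C(=O)O[C@H]2/C=C(\C)C[C@@H](O)/C=C(\C)CC/C=C(\C)CC[C@H]12
F5 | step 5 | (1S,2S,6R)-6-hydroxy-15-(phenylselanyl)cembra-3,7,11-trien-16,2-olide | CC1([Se]c3ccccc3)C(=O)O[C@H]2/C=C(\C)C[C@@H](O)/C=C(\C)CC/C=C(\C)CC[C@H]12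
F6 | step 3 | 1-(tert-butyldimethylsilyloxy)-1-methoxy-3-methylbuta-1,3-diene | C=C(C)C=C(OC)O[Si](C)(C)C(C)(C)C
F7 | step 3 | methyl (2E,5R,6E,10E)-5-hydroxy-3,7,11,15-tetramethylhexadeca-2,6,10,14-tetraenoate | COC(=O)/C=C(\C)C[C@@H](O)/C=C(\C)CC/C=C(\C)CCC=C(C)C
F8 | step 3 | (2E,5R,6E,10E)-3,7,11,15-tetramethylhexadeca-2,6,10,14-tetraene-1,5-diol | OC/C=C(\C)C[C@@H](O)/C=C(\C)CC/C=C(\C)CCC=C(C)C
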